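The earlier runs and the new flask stem from a simulated flask for an exercise; the scatter is artificial.

I choose to judge this flask by one number read from the autumn run, and to keep the cooling out of the reckoning for as long as the argument allows.

common to all: L 1.44 M

| charge | G | temperature | remark | time |
|---|---|---|---|---|
| autumn | 2.4 M | −20 °C | run made earlier |  |
| north-east | 1.2 M |  | at −20 °C throughout | 2.0 min |
| west | 1.2 M |  | at −20 °C until 3.0 min, from then on at −60 °C | 6.0 min |

autumn run (percent of the G charged): time / s: J / % = 10.0: 18.6; 20.0: 31.1; 30.0: 40.0; 40.0: 47.0; 50.0: 52.1; 60.0: 53.3; 80.0: 58.2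

(scatter of a reading: 0.5 percentage points)

- the earlier runs were read with a standard deviation of 0.5 percentage points
- candidate steps: G -> J; X <-> D; G <-> X; X -> Z; L + X -> Q; L <-> E
- the earlier runs do not show what temperature does; that part of a forecast is a guess

* which one finishes higher in amount of J, in percent of the G charged ("neither" within 2 percentage points) (north-east / west / neither)
* amount of J at the end, in percent of the G charged, north-east
* amount of J at the end, in percent of the G charged, west

I take X and D as passing quickly and staying low (a quasi-steady state), so that G falls in one exponential and each G lost splits in a fixed ratio. J then climbs toward a ceiling, with its shortfall shrinking at a rate k. Two readings at doubled time, 47.0% and 58.2%, give k = 0.0359 s⁻¹ and a ceiling S = 61.7%, both readings that carry the scatter of the autumn run; S is the share of the G lost that ends as J, its selectivity. As a test, these two put the earliest reading at 18.6%, and it was read at 18.6%.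

Now the two extremes. In one, the side stream out of X needs no L, so S carries over to the new charge unchanged. In the other, the side stream runs wholly by L + X → Q, so its ratio to J scales with cL. In this extreme, setting L ⇌ E aside, I reckon a mean cL of 0.980 M for autumn and of 1.21 M for the smaller charge of G, which is higher, and the ceiling drops to about 56.6%. A mixture of the two lies between these values.

North-east at 2.0 min has reached 98.6% of its ceiling, so I expect 55.8% to 60.8%. By this k, I reckon that west keeps 0.157% of its G at 3.0 min, hardly any, so the cooling acts on that remainder and I expect 56.6% to 61.7%. The two flasks have the same charge, so I give them one ceiling, and at S the gap between them comes to about 0.83 percentage points, less than 2 points, so I commit to neither.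

The forecast gives 56% for north-east, 57% for west and neither, with the remark “West may gain slightly from its extra time.”

North-east gives 61.0% and west 61.7%, so the answer is neither.

    G → J (k = 0.0220 s⁻¹, Ea = 59.0 kJ mol⁻¹)
    X ⇌ D (K = 0.850, k = 0.0690 s⁻¹, Ea = 72.0 kJ mol⁻¹, ΔH = 6.00 kJ mol⁻¹)
    G ⇌ X (K = 1.90, k = 0.0140 s⁻¹, Ea = 75.0 kJ mol⁻¹, ΔH = −20.0 kJ mol⁻¹)
    X → Z (k = 0.230 s⁻¹, Ea = 56.0 kJ mol⁻¹)
    L + X → Q (k = 0.00620 M⁻¹ s⁻¹, Ea = 60.0 kJ mol⁻¹)
    L ⇌ E (K = 1.60, k = 0.380 s⁻¹, Ea = 71.0 kJ mol⁻¹, ΔH = −11.0 kJ mol⁻¹)
    (constants at −20 °C)

West's answer moves by 5 points if it is read as early as 1.17 min, and S with k puts the shortfall at that time at 5.0 points. For the neighbour flask, west read at 15 min with 0.16% of its G left, S gives 61.7%, and that flask holds 61.8% of J, with 30% of its L charge left unbound.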